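The theta readings cannot tell a balance from a dead free enzyme, for a flat line looks the same either way, so I need the delta run to say which flat line this is.

the same everywhere: free enzyme 0.053 mol%
- theta: substrate 0.16 M; temperature 40 °C; the very flask that is asked about, followed so far
- delta: substrate 0.24 M; temperature 35 °C; run made earlier
- flask: substrate 0.16 M; temperature 40 °C; time 3.0 h

| run | time / min | target / % | substrate / % |
|---|---|---|---|
| theta | 15.0 | 67.2 | 25.3 |
| theta | 30.0 | 67.1 | 25.5 |
| theta | 80.0 | 66.8 | 24.9 |
| theta | 180 | 66.9 | 24.9 |
| delta | 2.00 | 31.7 | 66.8 |
| delta | 4.00 | 51.5 | 44.5 |
| delta | 5.00 | 57.1 | 36.9 |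
| delta | 8.00 | 65.5 | 25.4 |

(each reading ± 0.3 percentage points)

- amber: at 3.0 h raise the temperature by 20 K, then wait 50 min
- blue: at 3.0 h take out 90% of the target then present, then wait 50 min
- teal: at 3.0 h add free enzyme, 50.0% of the amount charged, then wait 50 min
- grey: change nothing and wait 50 min more

- target that was removed still counts
- steps under discussion: free enzyme -> unfolded enzyme; substrate + free enzyme <-> complex; complex <-> free enzyme + target; target <-> isomer of the product
- additions bring no volume worth counting

1. target, in percent of the substrate first charged, at 3.0 h
2. the remedy with the largest gain of target, or "none" below 2 percentage points (amber / blue / teal / grey / none)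
3. target present, with what was taken out counted in, in percent of the substrate first charged, after blue
4. target present, with what was taken out counted in, in percent of the substrate first charged, after grey

I draw the curve from the delta run, whose readings still rise, whereas the theta flask stands flat from its earliest reading at 15.0 min. In the delta run target stands at 31.7% after 2.00 min and, by straight interpolation, passes substrate at about 3.67 min. The level comes from the theta run, whose mean target is the quantity I carry: the resting share, the part of the material in a flask at this temperature that stands as target once the flask has come to balance, which is the equilibrium share under thermodynamic control, and here, if the flat line is a balance, it reads 67.0%. The first slope of the delta run, kept up, would reach that level by 4.23 min, but the curve bends and stands at 65.5% after 8.00 min.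

Mean substrate in the theta run is 25.1%, and the remaining 7.85% I read as isomer of the product. The delta run, with 0.24 M at 35 °C, arrives at substrate 25.4%, and I read that meeting as a balance, although that run ends there and a dead free enzyme stays possible. So target now is the resting share, and grey and teal change nothing; amber I do not reckon, since the share was read at 40 °C. Blue takes out 60.3% of the charge, the wait of 50 min is longer than the 15.0 min by which the theta flask stood flat, and the resting share of the remainder stands as 26.6% of the charge, which makes 86.9% counted in, a gain of 20 percentage points, larger than 2 points.

The forecast gives 67% now, blue as best, 85% after it, below my figure, and 66.9% after grey, on the ground “I therefore read the stall as equilibrium”.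

The flask gives 67.0% at 3.0 h, blue as best with a gain of 20 points, 86.9% after it and 67.0% after grey.

    free enzyme → unfolded enzyme (k = 1.52 × 10⁻⁵ s⁻¹, Ea = 210 kJ mol⁻¹)
    substrate + free enzyme ⇌ complex (K = 9.80 M⁻¹, k = 990 M⁻¹ s⁻¹, Ea = 44.0 kJ mol⁻¹, ΔH = −5.00 kJ mol⁻¹)
    complex ⇌ free enzyme + target (K = 0.274 M, k = 12.5 s⁻¹, Ea = 58.0 kJ mol⁻¹, ΔH = −24.0 kJ mol⁻¹)
    target ⇌ isomer of the product (K = 0.120, k = 0.00157 s⁻¹, Ea = 103 kJ mol⁻¹, ΔH = −64.0 kJ mol⁻¹)
    (constants at 40 °C)

In this flask the forward rate of target's loss to isomer of the product, the way back not counted, gives target a half-life of 7.4 min, short against the 3.0 h, while the loss of free enzyme to unfolded enzyme, which holds 11.0% of the catalyst at 180 min, makes no difference to target then. The resting share serves again twice: of the remainder after blue, 67.0% stands as target after the wait, and the neighbour flask read at 12 h, with 37.6% of its catalyst unfolded, holds target at 67.0%.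

All runs are simulated with constants of no real substance, noise included.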